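## Retrosynthetic overview

- Labdane numbering (C1–C20) is used. The diester comes from the 13S,14R triol 22, made from copalol 19 by asymmetric epoxidation and Payne rearrangement–opening; the 13E side chain comes from a C13≡C14 alkyne by carboalumination.
- The decalin is made in one operation from acyclic aldehyde 12 and 2-methylpropene: C2–C3 by radical addition, then C4–C5 (ring A) and C9–C10 (ring B) by cation–alkene closures. Ring A forms first, ring B second, and the formyl group on C2 is then removed.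
- Enabling feature: ring A holds the unit C3H2–C4(CH3)2, which is 2-methylpropene, next to an unsubstituted C2 that can serve as an aldehyde α-carbon. The quaternary C10 and the C8 exocyclic methylene mark the cation relay (E-C5=C10 alkene, C8=C9 allylsilane).
- Aldehyde 12 is assembled by Johnson–Claisen rearrangement (E-C5=C10), alkyne carbocupration/iodination (allylsilane geometry) and Negishi coupling (side chain).

Key step: step 6

Assumption: the facial model known for (2S,5S)-5-benzyl-2-tert-butyl-3-methylimidazolidin-4-one in enamine radical-cation α-alkylation (attack anti to the benzyl group) is taken to hold for 12 and predicts the 2S aldehyde; the (2R,5R) catalyst would be used if the opposite sense were found.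

## Route

Step 1
Reactants: 1 pent-4-ynal; 2 prop-1-en-2-ylmagnesium bromide
Product: 3 2-methylhept-1-en-6-yn-3-ol (racemic)
Conditions: THF, −78 → 0 °C; aqueous work-up
Reagents that add atoms: none
Why: Grignard 1,2-addition to the aldehyde should outrun deprotonation of the terminal alkyne at −78 °C, and the racemic carbinol centre is erased in step 2.

Step 2
Reactants: 3 2-methylhept-1-en-6-yn-3-ol; 4 triethyl orthoacetate
Product: 5 ethyl (4E)-4-methylnon-4-en-8-ynoate
Conditions: EtCO2H (cat.), neat in 4 (5 equiv), 140 °C, EtOH distilled off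
Reagents that add atoms: none
Why: Johnson–Claisen rearrangement through a chair transition state with the butynyl substituent equatorial should give the E-trisubstituted C5=C10 alkene and adds the two-carbon arm that becomes C2 and the temporary formyl carbon.

Step 3
Reactants: 5 ethyl (4E)-4-methylnon-4-en-8-ynoate; 6 [(trimethylsilyl)methyl]magnesium chloride
Product: 8 ethyl (4E,8Z)-9-iodo-4-methyl-8-[(trimethylsilyl)methyl]nona-4,8-dienoate, via alkenylcopper 7 (not isolated)
Conditions: CuBr·SMe2 (1 equiv per 6), LiBr, Et2O–THF, −30 → 20 °C; then I2, −40 °C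
Reagents that add atoms: iodine II
Why: Normant-type syn carbocupration of the terminal alkyne places the silylmethyl group on the internal carbon and copper on the terminal carbon, and iodinolysis with retention gives the iodoalkene with iodine cis to CH2SiMe3, while the non-basic organocopper reagent should leave the ester untouched.

Step 4
Reactants: 8 ethyl (4E,8Z)-9-iodo-4-methyl-8-[(trimethylsilyl)methyl]nona-4,8-dienoate; 9 (4-bromobut-1-yn-1-yl)trimethylsilane
Product: 11 ethyl (4E,8Z)-4-methyl-13-(trimethylsilyl)-8-[(trimethylsilyl)methyl]trideca-4,8-dien-12-ynoate, via organozinc bromide 10 (not isolated)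
Conditions: 9, Zn dust, LiCl, THF, 50 °C; then 8, Pd(PPh3)4 (5 mol%), THF, 40 °C
Reagents that add atoms: none
Why: Negishi coupling of the alkylzinc bromide with the alkenyl iodide proceeds with retention of alkene geometry, so the side chain ends up cis to CH2SiMe3 as needed for an equatorial C9 substituent after cyclization.

Step 5
Reactants: 11 ethyl (4E,8Z)-4-methyl-13-(trimethylsilyl)-8-[(trimethylsilyl)methyl]trideca-4,8-dien-12-ynoate
Product: 12 (4E,8Z)-4-methyl-13-(trimethylsilyl)-8-[(trimethylsilyl)methyl]trideca-4,8-dien-12-ynal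
Conditions: i-Bu2AlH (1.1 equiv), CH2Cl2, −78 °C; aq potassium sodium tartrate
Reagents that add atoms: none
Why: Partial ester reduction by i-Bu2AlH at −78 °C should stop at the aluminium hemiacetal, which releases the aldehyde on work-up, and the allylsilane and silylalkyne are inert.

Step 6
Reactants: 12 (4E,8Z)-4-methyl-13-(trimethylsilyl)-8-[(trimethylsilyl)methyl]trideca-4,8-dien-12-ynal; 13 2-methylpropene
Product: 14 (2S,4aS,8S,8aS)-4,4,8a-trimethyl-7-methylidene-8-[4-(trimethylsilyl)but-3-yn-1-yl]decahydronaphthalene-2-carbaldehyde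
Conditions: 13 (10 equiv, condensed), (2S,5S)-5-benzyl-2-tert-butyl-3-methylimidazolidin-4-one·CF3CO2H (20 mol%), Fe(phen)3(SbF6)3 (2.5 equiv), Na2HPO4 (2.5 equiv), H2O (3 equiv), acetone, −30 °C
Reagents that add atoms: none
Why: Proposed new method: the enamine of 12 is oxidized by the trivalent iron complex to a 3π-electron radical cation that adds through C2 to the CH2 end of 2-methylpropene (C2–C3), the tertiary C4 radical is oxidized to the cation, this closes ring A by attack on C5 of the E-C5=C10 alkene (C4–C5), and the C10 cation closes ring B by attack of the allylsilane at C9 with loss of silicon to leave the C8 exocyclic methylene. The closest known reaction is the organo-SOMO formal [4+2] cascade of aldehydes bearing a π-nucleophile with styrenes and other conjugated alkenes, and the closest cationic precedent is the allylsilane-terminated polyene bicyclization; new here are the unconjugated 1,1-dialkylalkene as radical acceptor and an alkene relay in place of an arene. Ring A is formed by intermolecular radical addition followed by a 6-endo-trig cationic closure, ring B by a 6-endo-trig closure in a chair–chair array. C2 is set by the catalyst (attack anti to the benzyl group gives 2S); C5 and C10 follow from anti addition across the E alkene in a chair whose C2 iminium substituent must be equatorial, since an axial group would face the axial methyls at C4 and C10; C9 follows from the Z-allylsilane in the second chair (side chain equatorial). The step needs the radical cation to take 2-methylpropene and not the alkenes of 12, which the excess of the gaseous alkene and the impossibility of a three- or four-membered closure onto C10=C5 should secure, and it needs the C4 cation to cyclize before it is trapped, which the non-nucleophilic SbF6 counter-ion and the non-participating cationic iminium at C2 favour.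

Step 7
Reactants: 14 (2S,4aS,8S,8aS)-4,4,8a-trimethyl-7-methylidene-8-[4-(trimethylsilyl)but-3-yn-1-yl]decahydronaphthalene-2-carbaldehyde
Product: 15 trimethyl{4-[(1S,4aS,8aS)-5,5,8a-trimethyl-2-methylidenedecahydronaphthalen-1-yl]but-1-yn-1-yl}silane
Conditions: RhCl(PPh3)3 (1.1 equiv), toluene, 110 °C
Reagents that add atoms: none
Why: Tsuji–Wilkinson decarbonylation (formyl C–H oxidative addition, CO extrusion, reductive elimination) removes the temporary formyl group and with it the relay stereocentre at C2, so both C2 epimers converge.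

Step 8
Reactants: 15 trimethyl{4-[(1S,4aS,8aS)-5,5,8a-trimethyl-2-methylidenedecahydronaphthalen-1-yl]but-1-yn-1-yl}silane
Product: 16 (1S,4aS,8aS)-1-(but-3-yn-1-yl)-5,5,8a-trimethyl-2-methylidenedecahydronaphthalene
Conditions: K2CO3 (0.2 equiv), MeOH, 25 °C
Reagents that add atoms: none
Why: Carbonate-catalysed methanolysis of the alkynylsilane (protodesilylation) frees the terminal alkyne without touching the exocyclic alkene.

Step 9
Reactants: 16 (1S,4aS,8aS)-1-(but-3-yn-1-yl)-5,5,8a-trimethyl-2-methylidenedecahydronaphthalene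
Product: 19 copalol [(2E)-3-methyl-5-[(1S,4aS,8aS)-5,5,8a-trimethyl-2-methylidenedecahydronaphthalen-1-yl]pent-2-en-1-ol], via alkenyldimethylalane 17 (not isolated), via lithium alkenylalanate 18 (not isolated)
Conditions: Me3Al (2.5 equiv), Cp2ZrCl2 (0.25 equiv), CH2Cl2, 0 → 25 °C; then n-BuLi, THF, −78 °C; (CH2O)n, −78 → 25 °C
Reagents that add atoms: trimethylaluminium C[Al](C)C; formaldehyde (from paraformaldehyde) C=O
Why: Zirconium-catalysed Negishi carboalumination adds methyl and aluminium syn across the terminal alkyne with methyl on the internal carbon, and hydroxymethylation of the alanate with retention fixes the 13E geometry, while the 1,1-disubstituted exocyclic alkene is not carbometalated.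

Step 10
Reactants: 19 copalol
Product: 20 [(2S,3S)-3-methyl-3-{2-[(1S,4aS,8aS)-5,5,8a-trimethyl-2-methylidenedecahydronaphthalen-1-yl]ethyl}oxiran-2-yl]methanol
Conditions: Ti(OiPr)4 (10 mol%), L-(+)-diethyl tartrate (12 mol%), t-BuOOH (2 equiv), 4 Å sieves, CH2Cl2, −20 °C
Reagents that add atoms: tert-butyl hydroperoxide CC(C)(C)OO
Why: Sharpless asymmetric epoxidation is specific for the allylic alcohol and with L-(+)-diethyl tartrate should give the 13S,14S epoxide (the sense that turns geraniol into its 2S,3S epoxide), and any minor decalin enantiomer from step 6 becomes a separable diastereomer.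

Step 11
Reactants: 20 [(2S,3S)-3-methyl-3-{2-[(1S,4aS,8aS)-5,5,8a-trimethyl-2-methylidenedecahydronaphthalen-1-yl]ethyl}oxiran-2-yl]methanol
Product: 22 (2R,3S)-3-methyl-5-[(1S,4aS,8aS)-5,5,8a-trimethyl-2-methylidenedecahydronaphthalen-1-yl]pentane-1,2,3-triol, via terminal epoxide 21 (not isolated)
Conditions: NaOH (0.5 M aq), t-BuOH, 75 °C
Reagents that add atoms: water O
Why: Payne rearrangement (alkoxide attack at C14 with inversion) gives the terminal epoxide, which hydroxide opens at primary C15, so C13 keeps its configuration and C14 is inverted to give the 13S,14R triol (net anti-dihydroxylation of the E alkene).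

Step 12
Reactants: 22 (2R,3S)-3-methyl-5-[(1S,4aS,8aS)-5,5,8a-trimethyl-2-methylidenedecahydronaphthalen-1-yl]pentane-1,2,3-triol
Product: 23 (2R,3S)-2,3-dihydroxy-3-methyl-5-[(1S,4aS,8aS)-5,5,8a-trimethyl-2-methylidenedecahydronaphthalen-1-yl]pentyl acetate
Conditions: AcCl (1.05 equiv), 2,4,6-collidine, CH2Cl2, −78 °C
Reagents that add atoms: acetyl chloride CC(=O)Cl
Why: Kinetic esterification with acetyl chloride and a hindered base at low temperature should acylate the primary hydroxyl in preference to the secondary and tertiary ones.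

Step 13
Reactants: 23 (2R,3S)-2,3-dihydroxy-3-methyl-5-[(1S,4aS,8aS)-5,5,8a-trimethyl-2-methylidenedecahydronaphthalen-1-yl]pentyl acetate
Product: 24 (2R,3S)-1-(acetyloxy)-3-hydroxy-3-methyl-5-[(1S,4aS,8aS)-5,5,8a-trimethyl-2-methylidenedecahydronaphthalen-1-yl]pentan-2-yl propanoate
Conditions: (EtCO)2O (1.5 equiv), Et3N, DMAP (10 mol%), CH2Cl2, 0 °C
Reagents that add atoms: propanoic anhydride CCC(=O)OC(=O)CC
Why: DMAP-catalysed acylation esterifies the secondary C14 hydroxyl while the tertiary C13 hydroxyl should not react at 0 °C, and the short, cold reaction limits acyl migration.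

## Compound list

1 | pent-4-ynal | C#CCCC=O | starting material
2 | prop-1-en-2-ylmagnesium bromide | CC(=C)[Mg]Br | starting material
3 | 2-methylhept-1-en-6-yn-3-ol (racemic) | C=C(C)C(O)CCC#C | intermediate
4 | triethyl orthoacetate | CC(OCC)(OCC)OCC | starting material
5 | ethyl (4E)-4-methylnon-4-en-8-ynoate | CCOC(=O)CC/C(C)=C/CCC#C | intermediate
6 | [(trimethylsilyl)methyl]magnesium chloride | C[Si](C)(C)C[Mg]Cl | starting material
7 | [(1Z,5E)-9-ethoxy-6-methyl-9-oxo-2-[(trimethylsilyl)methyl]nona-1,5-dien-1-yl]copper | CCOC(=O)CC/C(C)=C/CC/C(C[Si](C)(C)C)=C/[Cu] | intermediate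
8 | ethyl (4E,8Z)-9-iodo-4-methyl-8-[(trimethylsilyl)methyl]nona-4,8-dienoate | CCOC(=O)CC/C(C)=C/CC/C(C[Si](C)(C)C)=C/I | intermediate
9 | (4-bromobut-1-yn-1-yl)trimethylsilane | C[Si](C)(C)C#CCCBr | starting material
10 | bromo[4-(trimethylsilyl)but-3-yn-1-yl]zinc | C[Si](C)(C)C#CCC[Zn]Br | intermediate
11 | ethyl (4E,8Z)-4-methyl-13-(trimethylsilyl)-8-[(trimethylsilyl)methyl]trideca-4,8-dien-12-ynoate | CCOC(=O)CC/C(C)=C/CC/C(C[Si](C)(C)C)=C/CCC#C[Si](C)(C)C | intermediate
12 | (4E,8Z)-4-methyl-13-(trimethylsilyl)-8-[(trimethylsilyl)methyl]trideca-4,8-dien-12-ynal | O=CCC/C(C)=C/CC/C(C[Si](C)(C)C)=C/CCC#C[Si](C)(C)C | intermediate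
13 | 2-methylpropene | CC(C)=C | starting material
14 | (2S,4aS,8S,8aS)-4,4,8a-trimethyl-7-methylidene-8-[4-(trimethylsilyl)but-3-yn-1-yl]decahydronaphthalene-2-carbaldehyde | C=C1CC[C@H]2C(C)(C)C[C@H](C=O)C[C@]2(C)[C@H]1CCC#C[Si](C)(C)C | intermediate
15 | trimethyl{4-[(1S,4aS,8aS)-5,5,8a-trimethyl-2-methylidenedecahydronaphthalen-1-yl]but-1-yn-1-yl}silane | C=C1CC[C@H]2C(C)(C)CCC[C@]2(C)[C@H]1CCC#C[Si](C)(C)C | intermediate
16 | (1S,4aS,8aS)-1-(but-3-yn-1-yl)-5,5,8a-trimethyl-2-methylidenedecahydronaphthalene | C=C1CC[C@H]2C(C)(C)CCC[C@]2(C)[C@H]1CCC#C | intermediate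
17 | dimethyl{(1E)-2-methyl-4-[(1S,4aS,8aS)-5,5,8a-trimethyl-2-methylidenedecahydronaphthalen-1-yl]but-1-en-1-yl}alumane | C=C1CC[C@H]2C(C)(C)CCC[C@]2(C)[C@H]1CC/C(C)=C/[Al](C)C | intermediate
18 | lithium butyl(dimethyl){(1E)-2-methyl-4-[(1S,4aS,8aS)-5,5,8a-trimethyl-2-methylidenedecahydronaphthalen-1-yl]but-1-en-1-yl}aluminate | C=C1CC[C@H]2C(C)(C)CCC[C@]2(C)[C@H]1CC/C(C)=C/[Al-](C)(C)CCCC.[Li+] | intermediate
19 | copalol, (2E)-3-methyl-5-[(1S,4aS,8aS)-5,5,8a-trimethyl-2-methylidenedecahydronaphthalen-1-yl]pent-2-en-1-ol | C=C1CC[C@H]2C(C)(C)CCC[C@]2(C)[C@H]1CC/C(C)=C/CO | intermediate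
20 | [(2S,3S)-3-methyl-3-{2-[(1S,4aS,8aS)-5,5,8a-trimethyl-2-methylidenedecahydronaphthalen-1-yl]ethyl}oxiran-2-yl]methanol | C=C1CC[C@H]2C(C)(C)CCC[C@]2(C)[C@H]1CC[C@]3(C)O[C@H]3CO | intermediate
21 | (2S)-2-[(2R)-oxiran-2-yl]-4-[(1S,4aS,8aS)-5,5,8a-trimethyl-2-methylidenedecahydronaphthalen-1-yl]butan-2-ol | C=C1CC[C@H]2C(C)(C)CCC[C@]2(C)[C@H]1CC[C@](C)(O)[C@H]3CO3 | intermediate
22 | (2R,3S)-3-methyl-5-[(1S,4aS,8aS)-5,5,8a-trimethyl-2-methylidenedecahydronaphthalen-1-yl]pentane-1,2,3-triol | C=C1CC[C@H]2C(C)(C)CCC[C@]2(C)[C@H]1CC[C@](C)(O)[C@@H](CO)O | intermediate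
23 | (2R,3S)-2,3-dihydroxy-3-methyl-5-[(1S,4aS,8aS)-5,5,8a-trimethyl-2-methylidenedecahydronaphthalen-1-yl]pentyl acetate | C=C1CC[C@H]2C(C)(C)CCC[C@]2(C)[C@H]1CC[C@](C)(O)[C@@H](COC(C)=O)O | intermediate
24 | (2R,3S)-1-(acetyloxy)-3-hydroxy-3-methyl-5-[(1S,4aS,8aS)-5,5,8a-trimethyl-2-methylidenedecahydronaphthalen-1-yl]pentan-2-yl propanoate | C=C1CC[C@H]2C(C)(C)CCC[C@]2(C)[C@H]1CC[C@](C)(O)[C@@H](COC(C)=O)OC(=O)CC | target

## Step count and risks

Total steps: 13. Longest linear sequence: 13 (from pent-4-ynal).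

Steps most likely to fail:

**Step 6 (proposed new method).** The C4 cation may be intercepted by a second molecule of 2-methylpropene, by water or by proton loss before ring A closes, or the radical cation may add to the allylsilane of another molecule. The fallback sets out from 12 and comes back at 14, making the two bonds in separate known operations. Organo-SOMO α-allylation of 12 with trimethyl(2-methylallyl)silane (same imidazolidinone, (NH4)2Ce(NO3)6, NaHCO3, DME, −20 °C) should give (2S,4E,8Z)-4-methyl-2-(2-methylprop-2-en-1-yl)-13-(trimethylsilyl)-8-[(trimethylsilyl)methyl]trideca-4,8-dien-12-ynal F1. NaBH4 reduction gives the alcohol (2S,4E,8Z)-4-methyl-2-(2-methylprop-2-en-1-yl)-13-(trimethylsilyl)-8-[(trimethylsilyl)methyl]trideca-4,8-dien-12-yn-1-ol F2, and Ac2O/pyridine gives its acetate F3, because an aldehyde or a free hydroxyl would capture the cation. Cobalt-catalysed radical Markovnikov hydrochlorination (Co(BF4)2·6H2O, Schiff-base ligand, PhSiH3, TsCl, EtOH), which takes the 1,1-disubstituted alkene and cannot protodesilylate the allylsilane, gives the tertiary chloride (2R,4E,8Z)-2-(2-chloro-2-methylpropyl)-4-methyl-13-(trimethylsilyl)-8-[(trimethylsilyl)methyl]trideca-4,8-dien-12-yn-1-yl acetate F4. SnCl4 in CH2Cl2 at −78 °C ionizes the chloride, and the cation closes rings A and B with the C2 substituent equatorial and loss of silicon, giving [(2S,4aS,8S,8aS)-4,4,8a-trimethyl-7-methylidene-8-[4-(trimethylsilyl)but-3-yn-1-yl]decahydronaphthalen-2-yl]methyl acetate F5. i-Bu2AlH cleaves the acetate to the alcohol [(2S,4aS,8S,8aS)-4,4,8a-trimethyl-7-methylidene-8-[4-(trimethylsilyl)but-3-yn-1-yl]decahydronaphthalen-2-yl]methanol F6, and Dess–Martin periodinane returns aldehyde 14.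

**Step 7.** β-Hydride elimination from the alkylrhodium hydride, or rhodium-hydride migration of the exocyclic double bond, may erode the product. The fallback sets out from 14 and comes back at 15 by a radical decarboxylation. Pinnick oxidation (NaClO2, NaH2PO4, 2-methylbut-2-ene, t-BuOH/H2O) gives (2S,4aS,8S,8aS)-4,4,8a-trimethyl-7-methylidene-8-[4-(trimethylsilyl)but-3-yn-1-yl]decahydronaphthalene-2-carboxylic acid F7. Oxalyl chloride followed by sodium 2-thioxopyridin-1(2H)-olate gives the Barton ester 2-thioxopyridin-1(2H)-yl (2S,4aS,8S,8aS)-4,4,8a-trimethyl-7-methylidene-8-[4-(trimethylsilyl)but-3-yn-1-yl]decahydronaphthalene-2-carboxylate F8, and photolysis with t-BuSH gives 15.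

**Step 11.** Opening may be slow in the two-phase basic medium, or regiochemically impure if the Payne equilibration is incomplete or hydroxide attacks elsewhere. The fallback sets out from 19 and comes back at 22 with the opposite epoxide and the opposite regiochemistry of opening. Epoxidation with D-(−)-diethyl tartrate (Ti(OiPr)4, t-BuOOH) gives [(2R,3R)-3-methyl-3-{2-[(1S,4aS,8aS)-5,5,8a-trimethyl-2-methylidenedecahydronaphthalen-1-yl]ethyl}oxiran-2-yl]methanol F9. Acid-catalysed hydrolysis (HClO4 cat., THF/H2O, 0 °C) opens it at the tertiary C13 with inversion and gives the same 13S,14R triol 22.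

Further compounds
F1 | step 6 | (2S,4E,8Z)-4-methyl-2-(2-methylprop-2-en-1-yl)-13-(trimethylsilyl)-8-[(trimethylsilyl)methyl]trideca-4,8-dien-12-ynal | O=C[C@@H](CC(C)=C)C/C(C)=C/CC/C(C[Si](C)(C)C)=C/CCC#C[Si](C)(C)C
F2 | step 6 | (2S,4E,8Z)-4-methyl-2-(2-methylprop-2-en-1-yl)-13-(trimethylsilyl)-8-[(trimethylsilyl)methyl]trideca-4,8-dien-12-yn-1-ol | OC[C@@H](CC(C)=C)C/C(C)=C/CC/C(C[Si](C)(C)C)=C/CCC#C[Si](C)(C)C
F3 | step 6 | (2S,4E,8Z)-4-methyl-2-(2-methylprop-2-en-1-yl)-13-(trimethylsilyl)-8-[(trimethylsilyl)methyl]trideca-4,8-dien-12-yn-1-yl acetate | CC(=O)OC[C@@H](CC(C)=C)C/C(C)=C/CC/C(C[Si](C)(C)C)=C/CCC#C[Si](C)(C)C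
F4 | step 6 | (2R,4E,8Z)-2-(2-chloro-2-methylpropyl)-4-methyl-13-(trimethylsilyl)-8-[(trimethylsilyl)methyl]trideca-4,8-dien-12-yn-1-yl acetate | CC(=O)OC[C@@H](CC(C)(C)Cl)C/C(C)=C/CC/C(C[Si](C)(C)C)=C/CCC#C[Si](C)(C)C
F5 | step 6 | [(2S,4aS,8S,8aS)-4,4,8a-trimethyl-7-methylidene-8-[4-(trimethylsilyl)but-3-yn-1-yl]decahydronaphthalen-2-yl]methyl acetate | C=C1CC[C@H]2C(C)(C)C[C@H](COC(C)=O)C[C@]2(C)[C@H]1CCC#C[Si](C)(C)C
F6 | step 6 | [(2S,4aS,8S,8aS)-4,4,8a-trimethyl-7-methylidene-8-[4-(trimethylsilyl)but-3-yn-1-yl]decahydronaphthalen-2-yl]methanol | C=C1CC[C@H]2C(C)(C)C[C@H](CO)C[C@]2(C)[C@H]1CCC#C[Si](C)(C)C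
F7 | step 7 | (2S,4aS,8S,8aS)-4,4,8a-trimethyl-7-methylidene-8-[4-(trimethylsilyl)but-3-yn-1-yl]decahydronaphthalene-2-carboxylic acid | C=C1CC[C@H]2C(C)(C)C[C@H](C(=O)O)C[C@]2(C)[C@H]1CCC#C[Si](C)(C)C
F8 | step 7 | 2-thioxopyridin-1(2H)-yl (2S,4aS,8S,8aS)-4,4,8a-trimethyl-7-methylidene-8-[4-(trimethylsilyl)but-3-yn-1-yl]decahydronaphthalene-2-carboxylate | C=C1CC[C@H]2C(C)(C)C[C@H](C(=O)ON3C=CC=CC3=S)C[C@]2(C)[C@H]1CCC#C[Si](C)(C)C
F9 | step 11 | [(2R,3R)-3-methyl-3-{2-[(1S,4aS,8aS)-5,5,8a-trimethyl-2-methylidenedecahydronaphthalen-1-yl]ethyl}oxiran-2-yl]methanol | C=C1CC[C@H]2C(C)(C)CCC[C@]2(C)[C@H]1CC[C@@]3(C)O[C@@H]3CO
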